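**Strategy.** In the bornane core, the oxygen-bearing C2 and the benzylic-carbon-bearing C6 both adjoin the methylated bridgehead C1. An ortho-phenylene spans them to make the oxepine. Breaking C1–C6 and C4–C5 therefore dismantles the bicyclo[2.2.1]heptane and the seven-membered ring at once. In the forward direction the precursor is an achiral aryl vinyl ketone whose ortho oxygen sits on the internal carbon (C2) of a 1,5,5-trimethylcyclopentadiene. It undergoes a type 2 intramolecular Diels–Alder reaction on a chiral copper(II) Lewis acid. This creates both bonds, both rings and stereocentres C1, C4 and C6 in one operation. Exo hydride delivery then fixes C2, and formylation, acylation and demethylation finish the arene.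

Key step: step 9

Numbering used:
- Bornane atoms: C1 (CMe bridgehead), C2 (C–O), C3, C4 (CH bridgehead), C5, C6 (carries the benzylic carbon), C7 (CMe2).
- Arene atoms: Ar1 (bears the benzylic carbon), Ar2 (ring oxygen), then Ar3, Ar4, Ar5, Ar6 in sequence.

Assumption: the sense of induction in step 9 is derived from the square-planar chelate model established for s-cis acryloyl imides on Cu(II)–t-Bu-bis(oxazoline); should the antipode prevail, the equally available (S,S)-ligand is used.

Remark: the aryl dienyl ethers 9, 10, 13 and 14 are acid-labile, so chromatography on triethylamine-deactivated silica is assumed.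

Step 1
Reactants: 1 3,5-dimethoxyphenol
Product: 2 2-bromo-3,5-dimethoxyphenol
Conditions: NBS (1.0 equiv), CH2Cl2, −78 → 0 °C
Reagents that add atoms: N-bromosuccinimide, O=C1CCC(=O)N1Br
Why: Electrophilic aromatic bromination in which every free position is activated by all three oxygens, so sterics decide, and the two equivalent sites beside the small hydroxyl should be taken in preference to C4, which is wedged between two methoxy groups, while one equivalent of NBS at low temperature limits dibromination.

Step 2
Reactants: 3 2,2-dimethylcyclopentanone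
Product: 4 5,5-dimethylcyclopent-2-en-1-one
Conditions: IBX (2 equiv), DMSO, 75 °C
Reagents that add atoms: none
Why: IBX dehydrogenation of a ketone through its enol, in which only one α-carbon carries hydrogen because the other is quaternary, so a single enone can form and it cannot be oxidised further.

Step 3
Reactants: 4 5,5-dimethylcyclopent-2-en-1-one
Product: 5 rac-3,3-dimethyl-6-oxabicyclo[3.1.0]hexan-2-one
Conditions: 30% H2O2, NaOH (cat.), MeOH, 0 °C
Reagents that add atoms: hydrogen peroxide, OO
Why: Weitz–Scheffer nucleophilic epoxidation in which hydroperoxide adds to the unhindered β-carbon and the enolate closes the necessarily cis-fused oxirane (racemic, both centres being erased in step 4), the quaternary α′-carbon excluding enolisation side reactions.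

Step 4
Reactants: 2 2-bromo-3,5-dimethoxyphenol; 5 rac-3,3-dimethyl-6-oxabicyclo[3.1.0]hexan-2-one
Product: 7 2-(2-bromo-3,5-dimethoxyphenoxy)-5,5-dimethylcyclopent-2-en-1-one, via trans-hydroxy ketone 6 (not isolated)
Conditions: KH (0.2 equiv), THF–DMPU, 65 °C
Reagents that add atoms: none
Why: Known preparation of 2-aryloxyenones from α,β-epoxy ketones and phenols, in which the phenoxide opens the oxirane by SN2 at the carbonyl-activated α-carbon, the trans-β-hydroxy ketone 6 loses hydroxide by E1cB, and that hydroxide regenerates phenoxide so that base is needed only in catalytic amount.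

Step 5
Reactants: 7 2-(2-bromo-3,5-dimethoxyphenoxy)-5,5-dimethylcyclopent-2-en-1-one
Product: 9 2-(2-bromo-3,5-dimethoxyphenoxy)-5,5-dimethylcyclopenta-1,3-dien-1-yl trifluoromethanesulfonate, via potassium dienolate 8 (not isolated)
Conditions: KHMDS, THF, −78 °C; PhNTf2, −78 → 0 °C; H2O
Reagents that add atoms: N-phenylbis(trifluoromethanesulfonimide), O=S(=O)(N(c1ccccc1)S(=O)(=O)C(F)(F)F)C(F)(F)F
Why: Vinylogous (γ) deprotonation followed by O-sulfonylation, for which the ring CH2 is the only acidic site because the α′-carbon is quaternary and the aryl bromide has no ortho hydrogen, the hard triflating agent trapping the extended dienolate 8 on oxygen to give the cyclopentadienyl triflate.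

Step 6
Reactants: 9 2-(2-bromo-3,5-dimethoxyphenoxy)-5,5-dimethylcyclopenta-1,3-dien-1-yl trifluoromethanesulfonate
Product: 10 2-bromo-1,5-dimethoxy-3-[(2,3,3-trimethylcyclopenta-1,4-dien-1-yl)oxy]benzene
Conditions: Me2CuLi (from MeLi, CuI), THF, −20 → 0 °C
Reagents that add atoms: lithium dimethylcuprate, [Li+].C[Cu-]C
Why: Cuprate–enol triflate cross-coupling replaces C–OTf by C–CH3 with both double bonds held in place, so the 2-aryloxy-1,5,5-trimethylcyclopentadiene forms without any cationic or acidic step, and the electron-rich, doubly ortho-substituted aryl bromide should be inert to the cuprate at this temperature.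

Step 7
Reactants: 10 2-bromo-1,5-dimethoxy-3-[(2,3,3-trimethylcyclopenta-1,4-dien-1-yl)oxy]benzene; 11 acrolein
Product: 13 rac-1-{2,4-dimethoxy-6-[(2,3,3-trimethylcyclopenta-1,4-dien-1-yl)oxy]phenyl}prop-2-en-1-ol, via aryllithium 12 (not isolated)
Conditions: n-BuLi, THF, −78 °C; 11, −78 °C; H2O
Reagents that add atoms: none
Why: Bromine–lithium exchange followed by 1,2-addition of the aryllithium to acrolein, the exchange at −78 °C being much faster than any deprotonation of the diene, whose ring has no acidic C–H because its sp3 carbon is quaternary, and the new carbinol centre (racemic) being removed in step 8.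

Step 8
Reactants: 13 rac-1-{2,4-dimethoxy-6-[(2,3,3-trimethylcyclopenta-1,4-dien-1-yl)oxy]phenyl}prop-2-en-1-ol
Product: 14 1-{2,4-dimethoxy-6-[(2,3,3-trimethylcyclopenta-1,4-dien-1-yl)oxy]phenyl}prop-2-en-1-one (achiral)
Conditions: DMP, NaHCO3, CH2Cl2, 0 °C; used at once, kept cold
Reagents that add atoms: none
Why: Dess–Martin oxidation of a doubly activated (benzylic and allylic) alcohol is fast at 0 °C, the bicarbonate buffer protects the acid-labile dienyl ether, and the short cold procedure lets 14 be passed on before an uncatalysed cycloaddition can set in.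

Step 9
Reactants: 14 1-{2,4-dimethoxy-6-[(2,3,3-trimethylcyclopenta-1,4-dien-1-yl)oxy]phenyl}prop-2-en-1-one
Product: 15 (1R,4R,6R)-tetracyclic enol ether ketone (born-2-ene bridged from C2 through O–Ar2–Ar1–C(=O) to endo C6; OMe at Ar4 and Ar6)
Conditions: [Cu((R,R)-t-Bu-box)](SbF6)2 (20 mol %), 4 Å MS, CH2Cl2 (0.005 M, slow addition of 14), −40 → −20 °C
Reagents that add atoms: none
Why: Proposed new method: the ketone oxygen and the oxygen of the adjacent Ar6 methoxy group should bind Cu(II) in a six-membered chelate that holds the enone s-cis with its vinyl group turned towards the diene, and a concerted but asynchronous [4+2] follows in which C5–C4 forms ahead of the congested C6–C1 bond. The closest known reaction types are type 2 intramolecular Diels–Alder reactions with four-atom tethers and Cu(II)–bis(oxazoline)-catalysed additions of cyclopentadiene to chelating acryloyl dienophiles, whereas a cyclopentadiene tethered through its internal carbon, and its enantioselective cyclisation, have not been shown. The carbocyclic six-membered ring C1–C6 closes by the cycloaddition itself and, as C7 already links C1 and C4, becomes the bicyclo[2.2.1]heptene, while the oxepine (O, C2, C1, C6, C=O, Ar1, Ar2) closes in the 1,3-bridged mode when C6 meets C1, the other orientation requiring an eight-membered ring with a trans bridgehead alkene. C1, C4 and C6 arise from one suprafacial addition, their relative configuration being dictated by the tether, which can reach C2 only if the acyl carbon lies endo, and their absolute configuration by the ligand, whose tert-butyl group covers the Re face of the enone α-carbon so that the diene swings onto the Si face. The step needs diene-face selectivity and a catalysed intramolecular path that outruns dimerisation and the racemic background, which is served by high dilution, by the quaternary C7 (no 1,5-hydrogen shift, hindered dimerisation) and by the electronic mismatch between the 2-aryloxy diene and the enforced regiochemistry, while both ortho positions of the aryl ketone are blocked so that Nazarov closure is excluded.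

Step 10
Reactants: 15 (1R,4R,6R)-tetracyclic enol ether ketone
Product: 17 (1R,2S,4R,6S)-dimethoxy tetracycle (bornane bridged from endo C2–O to endo C6–CH2 by the arene), via saturated ketone 16 (not isolated)
Conditions: Et3SiH (6 equiv), TFA–CH2Cl2 (1:1), 0 °C → rt; H2O
Reagents that add atoms: none
Why: Ionic hydrogenation in which protonation of the enol ether at C3 gives the C2 oxocarbenium ion, which can accept hydride only on its exo face because the oxygen is tied through the arene to the endo substituent at C6 (endo attack would demand a trans-bridged seven-membered ring), so that C2 is set as S with endo oxygen, after which the electron-rich aryl ketone of 16 is taken to CH2 by two further hydride transfers through the strongly stabilised benzylic cation.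

Step 11
Reactants: 17 (1R,2S,4R,6S)-dimethoxy tetracycle
Product: 19 Ar3-carbaldehyde of 17, via iminium chloride 18 (not isolated)
Conditions: POCl3, DMF, 0 °C → rt; aq NaOAc
Reagents that add atoms: N,N-dimethylformamide, CN(C)C=O; water, O
Why: Vilsmeier–Haack formylation stops after one substitution, and the bulky chloroiminium ion should choose Ar3, flanked by the ring oxygen whose alkyl group is tied back into the oxepine, over Ar5, which is hemmed in by two methoxy groups (the Ar6 methyl being pushed towards it by the benzylic CH2), the same preference as is known for the position next to the ring oxygen in 5,7-dialkoxychromans.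

Step 12
Reactants: 19 Ar3-carbaldehyde of 17; 20 isovaleraldehyde
Product: 23 hydroxy aldehyde (Ar3-CHO, Ar5-CH(OH)CH2CHMe2; both carbinol epimers), via amino alkoxide 21 (not isolated), via aryllithium 22 (not isolated)
Conditions: LiN(Me)CH2CH2NMe2 (from the amine and n-BuLi), THF, −20 °C; n-BuLi, −20 → 0 °C; 20, −78 °C; H2O
Reagents that add atoms: none
Why: In situ protection of the aldehyde as its lithium α-amino alkoxide followed by directed ortho-metalation, for which Ar5–H is the only aromatic hydrogen left and lies between two methoxy groups, so that n-BuLi can lithiate nowhere else, the aryllithium adds to isovaleraldehyde, work-up releases the formyl group, and the new carbinol centre disappears in step 13.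

Step 13
Reactants: 23 hydroxy aldehyde
Product: 24 keto aldehyde dimethyl ether (Ar3-CHO, Ar5-isovaleryl, OMe at Ar4 and Ar6)
Conditions: DMP, CH2Cl2, rt
Reagents that add atoms: none
Why: Dess–Martin oxidation converts the secondary benzylic alcohol into the ketone and leaves the aryl aldehyde, the ethers and all four stereocentres untouched.

Step 14
Reactants: 24 keto aldehyde dimethyl ether
Product: 25 target CNP0246493.1, (1R,2S,4R,6S) in bornane numbering
Conditions: BCl3 (5 equiv), CH2Cl2, −78 → 0 °C; H2O
Reagents that add atoms: none
Why: Chelation-assisted aryl methyl ether cleavage with BCl3, in which each methoxy group sits ortho to a carbonyl oxygen that delivers boron to it and is lost by chloride attack on the unhindered methyl carbon, whereas the ring ether is secondary, neopentyl and endo on the bornane, so that it is closed to SN2 and lacks σ-assistance for ionisation.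

**Compound list**

1 | 3,5-dimethoxyphenol | COc1cc(O)cc(OC)c1 | starting material
2 | 2-bromo-3,5-dimethoxyphenol | COc1cc(O)c(Br)c(OC)c1 | intermediate
3 | 2,2-dimethylcyclopentanone | CC1(C)CCCC1=O | starting material
4 | 5,5-dimethylcyclopent-2-en-1-one | CC1(C)CC=CC1=O | intermediate
5 | rac-3,3-dimethyl-6-oxabicyclo[3.1.0]hexan-2-one (cis-fused epoxy ketone, one enantiomer drawn) | CC1(C)C[C@@H]2O[C@@H]2C1=O | intermediate
6 | rac-trans-2-(2-bromo-3,5-dimethoxyphenoxy)-3-hydroxy-5,5-dimethylcyclopentanone (one enantiomer drawn) | CC1(C)C[C@H](O)[C@@H](Oc2cc(OC)cc(OC)c2Br)C1=O | intermediate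
7 | 2-(2-bromo-3,5-dimethoxyphenoxy)-5,5-dimethylcyclopent-2-en-1-one | COc1cc(OC2=CCC(C)(C)C2=O)c(Br)c(OC)c1 | intermediate
8 | potassium 2-(2-bromo-3,5-dimethoxyphenoxy)-5,5-dimethylcyclopenta-1,3-dien-1-olate | COc1cc(OC2=C([O-])C(C)(C)C=C2)c(Br)c(OC)c1.[K+] | intermediate
9 | 2-(2-bromo-3,5-dimethoxyphenoxy)-5,5-dimethylcyclopenta-1,3-dien-1-yl trifluoromethanesulfonate | COc1cc(OC2=C(OS(=O)(=O)C(F)(F)F)C(C)(C)C=C2)c(Br)c(OC)c1 | intermediate
10 | 2-bromo-1,5-dimethoxy-3-[(2,3,3-trimethylcyclopenta-1,4-dien-1-yl)oxy]benzene | COc1cc(OC2=C(C)C(C)(C)C=C2)c(Br)c(OC)c1 | intermediate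
11 | acrolein | C=CC=O | starting material
12 | {2,4-dimethoxy-6-[(2,3,3-trimethylcyclopenta-1,4-dien-1-yl)oxy]phenyl}lithium | [Li]c1c(OC)cc(OC)cc1OC1=C(C)C(C)(C)C=C1 | intermediate
13 | rac-1-{2,4-dimethoxy-6-[(2,3,3-trimethylcyclopenta-1,4-dien-1-yl)oxy]phenyl}prop-2-en-1-ol | C=CC(O)c1c(OC)cc(OC)cc1OC1=C(C)C(C)(C)C=C1 | intermediate
14 | 1-{2,4-dimethoxy-6-[(2,3,3-trimethylcyclopenta-1,4-dien-1-yl)oxy]phenyl}prop-2-en-1-one (achiral key-step precursor) | C=CC(=O)c1c(OC)cc(OC)cc1OC1=C(C)C(C)(C)C=C1 | intermediate
15 | (1R,4R,6R)-tetracyclic enol ether ketone: 1,7,7-trimethylbicyclo[2.2.1]hept-2-ene with C2–O–Ar2 and endo C6–C(=O)–Ar1, OMe at Ar4 and Ar6 | COc1cc2c(c(OC)c1)C(=O)[C@@H]1C[C@@H]3C=C(O2)[C@@]1(C)C3(C)C | intermediate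
16 | (1R,2S,4R,6R)-saturated tetracyclic ketone (endo C2–O, endo C6–C(=O)) | COc1cc2c(c(OC)c1)C(=O)[C@@H]1C[C@@H]3C[C@H](O2)[C@@]1(C)C3(C)C | intermediate
17 | (1R,2S,4R,6S)-dimethoxy tetracycle (endo C2–O, endo C6–CH2, H at Ar3 and Ar5) | COc1cc2c(c(OC)c1)C[C@@H]1C[C@@H]3C[C@H](O2)[C@@]1(C)C3(C)C | intermediate
18 | Ar3-(dimethyliminiomethyl) chloride of 17 | COc1c(C=[N+](C)C)c2c(c(OC)c1)C[C@@H]1C[C@@H]3C[C@H](O2)[C@@]1(C)C3(C)C.[Cl-] | intermediate
19 | Ar3-carbaldehyde of 17 | COc1c(C=O)c2c(c(OC)c1)C[C@@H]1C[C@@H]3C[C@H](O2)[C@@]1(C)C3(C)C | intermediate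
20 | isovaleraldehyde | CC(C)CC=O | starting material
21 | lithium α-amino alkoxide of 19 (hemiaminal carbon epimeric, of no consequence) | COc1c(C([O-])N(C)CCN(C)C)c2c(c(OC)c1)C[C@@H]1C[C@@H]3C[C@H](O2)[C@@]1(C)C3(C)C.[Li+] | intermediate
22 | Ar5-lithiated 21 | COc1c(C([O-])N(C)CCN(C)C)c2c(c(OC)c1[Li])C[C@@H]1C[C@@H]3C[C@H](O2)[C@@]1(C)C3(C)C.[Li+] | intermediate
23 | hydroxy aldehyde: Ar3-CHO, Ar5-(1-hydroxy-3-methylbutyl), both carbinol epimers | COc1c(C=O)c2c(c(OC)c1C(O)CC(C)C)C[C@@H]1C[C@@H]3C[C@H](O2)[C@@]1(C)C3(C)C | intermediate
24 | keto aldehyde dimethyl ether: Ar3-CHO, Ar5-isovaleryl | COc1c(C=O)c2c(c(OC)c1C(=O)CC(C)C)C[C@@H]1C[C@@H]3C[C@H](O2)[C@@]1(C)C3(C)C | intermediate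
25 | CNP0246493.1 | CC(C)CC(=O)c1c(O)c(C=O)c2c(c1O)C[C@@H]1C[C@@H]3C[C@H](O2)[C@@]1(C)C3(C)C | target

**Step count.** Total: 14 steps. Longest linear sequence: 13 steps (3 → 25, steps 2–14); step 1 is convergent.

**Steps most likely to fail**

**Step 9.**
- What may go wrong: slow bond formation at the fully substituted diene terminus, competing dimerisation, weak chelation by the aryl methyl ether, or an uncatalysed background cyclisation that erodes the enantiomeric purity.
- Approach of the fallback: it closes the two rings one after the other by known reactions, sets out from 4 and comes back at 16.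
- Diene: methyllithium addition to 4 gives 1,5,5-trimethylcyclopent-2-en-1-ol F1. Acid-catalysed 1,4-dehydration (cat. p-TsOH, the usual access to alkylcyclopentadienes) gives 1,5,5-trimethylcyclopenta-1,3-diene F2.
- Cycloaddition: an intermolecular Diels–Alder reaction with commercial 3-acryloyl-1,3-oxazolidin-2-one on the same Cu(II)–(R,R)-t-Bu-box catalyst gives the endo "ortho" imide F3. LiOH/H2O2 then frees the endo carboxylic acid F4.
- Setting the endo C2–O bond: iodolactonisation (I2, NaHCO3) lets the endo carboxylate attack C2 and gives the exo-iodo lactone F5. Bu3SnH/AIBN reduces it to the lactone F6, so that the endo C2–O bond is secured.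
- Aryl unit: NBS bromination of commercial 1-fluoro-3,5-dimethoxybenzene gives 2-bromo-1-fluoro-3,5-dimethoxybenzene F7. n-BuLi at −78 °C converts it into the aryllithium F8, which opens F6 to the hydroxy ketone F9.
- Oxepine closure: KHMDS in DMF closes the ring by intramolecular SNAr at the fluoride ortho to the ketone. Only the endo acyl epimer can cyclise. This delivers 16, and step 10 then has only to deoxygenate the ketone.

**Step 11.**
- What may go wrong: insufficient discrimination between Ar3 and Ar5 in the electrophilic substitution.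
- Approach of the fallback: it makes the other regioisomer productive, sets out from 17 and comes back at 24.
- Sequence: the separated Ar5-carbaldehyde F11 is treated with isobutylmagnesium bromide to give the carbinol F12. Dess–Martin oxidation gives the Ar5-isovaleryl ketone F13. Rieche formylation (Cl2CHOMe, TiCl4) at Ar3, then the only free position, gives 24. Both formylation isomers thus converge on the same compound.

**Step 6.**
- What may go wrong: sluggish coupling at the neopentyl-type triflate, S–O cleavage back to the dienolate, or attack of the cuprate on the aryl bromide.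
- Approach of the fallback: it avoids the triflate altogether, sets out from 7 and comes back at 10.
- Sequence: MeLi/CeCl3 adds 1,2 to the ketone to give the tertiary allylic alcohol F10. Catalytic p-TsOH over 4 Å molecular sieves ionises it to the allyl cation, which loses the ring CH2 proton. This is a 1,4-dehydration as practised for alkylcyclopentadienes, and any exocyclic methylene isomer equilibrates to the endocyclic diene under the same conditions. The product is 10.

**Further compounds**

F1 | step 9 | rac-1,5,5-trimethylcyclopent-2-en-1-ol | CC1(O)C=CCC1(C)C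
F2 | step 9 | 1,5,5-trimethylcyclopenta-1,3-diene | CC1=CC=CC1(C)C
F3 | step 9 | 3-{[(1R,4R,6R; bornane numbering)-1,7,7-trimethylbicyclo[2.2.1]hept-2-en-6-endo-yl]carbonyl}-1,3-oxazolidin-2-one | O=C(N1CCOC1=O)[C@@H]1C[C@@H]2C=C[C@@]1(C)C2(C)C
F4 | step 9 | corresponding 6-endo-carboxylic acid | OC(=O)[C@@H]1C[C@@H]2C=C[C@@]1(C)C2(C)C
F5 | step 9 | 3-exo-iodo 2-endo,6-endo γ-lactone | O=C4[C@@H]1C[C@@H]3[C@@H](I)[C@H](O4)[C@@]1(C)C3(C)C
F6 | step 9 | 2-endo,6-endo γ-lactone of the bornane | O=C4[C@@H]1C[C@@H]3C[C@H](O4)[C@@]1(C)C3(C)C
F7 | step 9 | 2-bromo-1-fluoro-3,5-dimethoxybenzene | COc1cc(F)c(Br)c(OC)c1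
F8 | step 9 | (2-fluoro-4,6-dimethoxyphenyl)lithium | [Li]c1c(F)cc(OC)cc1OC
F9 | step 9 | (2-fluoro-4,6-dimethoxyphenyl) 2-endo-hydroxybornan-6-endo-yl ketone | COc1cc(F)c(c(OC)c1)C(=O)[C@@H]1C[C@@H]3C[C@H](O)[C@@]1(C)C3(C)C
F10 | step 6 | rac-2-(2-bromo-3,5-dimethoxyphenoxy)-1,5,5-trimethylcyclopent-2-en-1-ol | COc1cc(OC2=CCC(C)(C)C2(C)O)c(Br)c(OC)c1
F11 | step 11 | Ar5-carbaldehyde of 17 | COc1cc2c(c(OC)c1C=O)C[C@@H]1C[C@@H]3C[C@H](O2)[C@@]1(C)C3(C)C
F12 | step 11 | Ar5-(1-hydroxy-3-methylbutyl) derivative of 17 (both carbinol epimers) | COc1cc2c(c(OC)c1C(O)CC(C)C)C[C@@H]1C[C@@H]3C[C@H](O2)[C@@]1(C)C3(C)C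
F13 | step 11 | Ar5-isovaleryl derivative of 17 | COc1cc2c(c(OC)c1C(=O)CC(C)C)C[C@@H]1C[C@@H]3C[C@H](O2)[C@@]1(C)C3(C)C
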